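**Retrosynthetic overview**

1. Target 24 comes from chemoselective esterification of naphthazarin diol 22 with (R)-2-methylbutanoic acid 23; 22 comes from global desilylation of quinone 21.
2. Ring order: the dioxygenated benzo ring is bought (1); a four-membered ring is fused onto it by aryne [2+2] cycloaddition (steps 1–5, dione 8); the quinone ring is formed last (step 11).
3. Key disconnection, quinone ring C1(=O)–C2(side chain)=C3H–C4(=O): C4 is one carbonyl of 8 and C3/C2 are the terminal alkyne of 16; C1 is the other carbonyl of 8, released as a ketene carbon when the strained four-membered ring opens, and it closes the six-membered ring by bonding to C2.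
4. Enabling feature: the C2=C3 double bond lies between two aryl ketone carbons (C1, C4) on a benzo ring with identical oxygen substituents at C5 and C8, so dione 8 is C2v-symmetric and the alkyne may add to either carbonyl.
5. Side chain 16 comes from Zn–ProPhenol alkynylation of enal 12 (sets C1′ as R); 12 comes from cross-metathesis of 2-methylbut-3-en-2-ol with crotonaldehyde (sets the E-alkene and the tertiary carbinol).

Key step: step 11

Assumption: (R)-2-methylbutanoic acid (23) is taken as a purchasable, enantiopure reagent, and the naphthazarin is written throughout in the tautomer of the target SMILES.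

**Route**

Step 1
Reactants: 1 2-bromo-1,4-dimethoxybenzene; 2 1,1-dimethoxyethene
Product: 4 3,6-dimethoxybenzocyclobutenone (2,5-dimethoxybicyclo[4.2.0]octa-1,3,5-trien-7-one), via dimethyl ketal 3 (not isolated)
Conditions: NaNH2, THF, reflux; then 1 M HCl (cat.), THF/H2O, rt
Reagents that add atoms: water, O
Why: Base-induced elimination should give symmetrical 3,6-dimethoxybenzyne, which undergoes a regiochemically unambiguous aryne [2+2] cycloaddition with the electron-rich ketene acetal, and acidic ketal hydrolysis of 3 then unmasks the ketone.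

Step 2
Reactants: 4 3,6-dimethoxybenzocyclobutenone
Product: 5 2,2-dibromo-3,6-dimethoxybenzocyclobutenone
Conditions: NBS (2.2 equiv), (PhCO2)2 (cat.), CCl4, reflux
Reagents that add atoms: N-bromosuccinimide, O=C1CCC(=O)N1Br
Why: Wohl–Ziegler radical bromination at the only benzylic, carbonyl-activated CH2 should install both bromines, the radical conditions disfavouring nuclear bromination of the dimethoxy ring.

Step 3
Reactants: 5 2,2-dibromo-3,6-dimethoxybenzocyclobutenone
Product: 6 3,6-dimethoxybenzocyclobutene-1,2-dione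
Conditions: AgOCOCF3 (2.2 equiv), MeCN/H2O, rt to 50 °C
Reagents that add atoms: water, O
Why: Silver-assisted hydrolysis of the benzylic gem-dibromide, with ionisation helped by the ortho-methoxy arene, should give the acid-stable 1,2-dione.

Step 4
Reactants: 6 3,6-dimethoxybenzocyclobutene-1,2-dione
Product: 7 3,6-dihydroxybenzocyclobutene-1,2-dione
Conditions: BBr3, CH2Cl2, −78 °C to rt; then H2O
Reagents that add atoms: none
Why: Lewis-acid cleavage of the two aryl methyl ethers (BBr3 demethylation) is assisted by the ortho acyl groups and should leave the acid-tolerant dione intact.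

Step 5
Reactants: 7 3,6-dihydroxybenzocyclobutene-1,2-dione
Product: 8 3,6-bis(tert-butyldimethylsilyloxy)benzocyclobutene-1,2-dione
Conditions: TBSOTf, 2,6-lutidine, CH2Cl2, −78 to 0 °C
Reagents that add atoms: tert-butyldimethylsilyl triflate, CC(C)(C)[Si](C)(C)OS(=O)(=O)C(F)(F)F
Why: Phenol silylation with a silyl triflate and a non-nucleophilic base avoids nucleophilic opening of the electrophilic dione and installs protection removable later by fluoride.

Step 6
Reactants: 9 2-methylbut-3-en-2-ol; 10 (E)-but-2-enal (crotonaldehyde, excess)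
Product: 11 (E)-4-hydroxy-4-methylpent-2-enal
Conditions: second-generation Hoveyda–Grubbs catalyst RuCl2(=CH-C6H4-2-OiPr)(SIMes) (cat.), CH2Cl2, 40 °C
Reagents that add atoms: none
Why: Olefin cross-metathesis between a tertiary allylic alcohol that does not homodimerise and an enal, with loss of propene, should give the E-enal under thermodynamic control.

Step 7
Reactants: 11 (E)-4-hydroxy-4-methylpent-2-enal
Product: 12 (E)-4-methyl-4-(triethylsilyloxy)pent-2-enal
Conditions: TESOTf, 2,6-lutidine, CH2Cl2, −78 °C
Reagents that add atoms: triethylsilyl triflate, CC[Si](CC)(CC)OS(=O)(=O)C(F)(F)F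
Why: Silyl triflate silylation masks the hindered tertiary hydroxyl, which would otherwise consume the zinc and lithium reagents used later.

Step 8
Reactants: 12 (E)-4-methyl-4-(triethylsilyloxy)pent-2-enal; 13 ethynyltrimethylsilane
Product: 14 (3R,4E)-6-methyl-6-(triethylsilyloxy)-1-(trimethylsilyl)hept-4-en-1-yn-3-ol
Conditions: (S,S)-ProPhenol (10 mol %), Ph3P=O (20 mol %), Me2Zn (3 equiv), PhMe, 0–4 °C; aq NH4Cl
Reagents that add atoms: none
Why: Catalytic asymmetric alkynylation of an enal with the dinuclear zinc–ProPhenol catalyst (Trost alkynylation), in which the (S,S)-ligand is expected to deliver the zinc acetylide to the Si face of the non-enolisable aldehyde and so set the carbinol carbon as R.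

Step 9
Reactants: 14 (3R,4E)-6-methyl-6-(triethylsilyloxy)-1-(trimethylsilyl)hept-4-en-1-yn-3-ol
Product: 15 (3R,4E)-6-methyl-6-(triethylsilyloxy)hept-4-en-1-yn-3-ol
Conditions: K2CO3 (cat.), MeOH, 0 °C
Reagents that add atoms: none
Why: Base-catalysed methanolysis of the alkynyl C–Si bond (protodesilylation) should leave the hindered tertiary triethylsilyl ether and the stereocentre untouched.

Step 10
Reactants: 15 (3R,4E)-6-methyl-6-(triethylsilyloxy)hept-4-en-1-yn-3-ol
Product: 16 (3R,4E)-6-methyl-3,6-bis(triethylsilyloxy)hept-4-en-1-yne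
Conditions: TESCl, imidazole, CH2Cl2, 0 °C to rt
Reagents that add atoms: chlorotriethylsilane, CC[Si](Cl)(CC)CC
Why: Imidazole-promoted silylation of the secondary propargylic alcohol protects it for the acetylide chemistry without touching the alkyne C–H or the stereocentre.

Step 11
Reactants: 16 (3R,4E)-6-methyl-3,6-bis(triethylsilyloxy)hept-4-en-1-yne; 8 3,6-bis(tert-butyldimethylsilyloxy)benzocyclobutene-1,2-dione
Product: 21 5,8-bis(tert-butyldimethylsilyloxy)-2-[(1R,2E)-4-methyl-1,4-bis(triethylsilyloxy)pent-2-en-1-yl]naphthalene-1,4-dione, via lithium acetylide 17 (not isolated), via alkynyl carbinol 18 (not isolated), via quinoid vinylketene 19 (not isolated), via aryl diradical 20 (not isolated)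
Conditions: n-BuLi, THF, −78 °C; 8, THF, −78 °C; aq NH4Cl at −78 °C, extraction, solvent exchange; degassed p-xylene, 138 °C, dark
Reagents that add atoms: none
Why: Acetylide 17 adds once to either of the two equivalent carbonyls of C2v-symmetric 8 and the cold quench gives carbinol 18 as an inconsequential epimer mixture, which on heating undergoes 4π-electrocyclic opening of the strained four-membered ring with the hydroxyl rotating outward and the alkynyl inward, so that the alkyne sits next to the ketene carbon of o-quinoid vinylketene 19. The ketene carbon then bonds to the distal alkyne carbon (the future side-chain-bearing ring carbon), which closes the quinone ring and rearomatises the benzo ring to give σ,π-diradical 20, and net transfer of the hydroxyl hydrogen to the ring radical carbon should give quinone 21 directly at the correct oxidation level. The closest known reaction type is the Moore rearrangement of 4-alkynyl-4-hydroxycyclobutenones, including benzo-fused cases that give 1,4-naphthoquinones. The ring is closed in a six-membered, endo-type cycloaromatisation of the enynyl ketene, related to the Myers–Saito cyclisation. No stereocentre is formed, since the carbinol carbon becomes a carbonyl and the silyloxy-bearing side-chain centre is remote from all bond changes under neutral thermal conditions. The selectivity needed is six- over five-membered closure, which the sp3, non-radical-stabilising substituent on the alkyne terminus should secure, while the symmetry of 8 removes any regiochemical question in the addition.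

Step 12
Reactants: 21 5,8-bis(tert-butyldimethylsilyloxy)-2-[(1R,2E)-4-methyl-1,4-bis(triethylsilyloxy)pent-2-en-1-yl]naphthalene-1,4-dione
Product: 22 2-[(1R,2E)-1,4-dihydroxy-4-methylpent-2-en-1-yl]-5,8-dihydroxynaphthalene-1,4-dione
Conditions: HF·pyridine, excess pyridine, THF, 0 °C to rt, dark
Reagents that add atoms: none
Why: Fluoride-mediated desilylation should cleave the two aryl and two alkyl silyl ethers under buffered, weakly acidic conditions that the naphthazarin and both allylic alcohols tolerate.

Step 13
Reactants: 22 2-[(1R,2E)-1,4-dihydroxy-4-methylpent-2-en-1-yl]-5,8-dihydroxynaphthalene-1,4-dione; 23 (R)-2-methylbutanoic acid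
Product: 24 (1R,2E)-1-(5,8-dihydroxy-1,4-dioxo-1,4-dihydronaphthalen-2-yl)-4-hydroxy-4-methylpent-2-en-1-yl (2R)-2-methylbutanoate
Conditions: DCC, DMAP (cat.), CH2Cl2, 0 °C, dark
Reagents that add atoms: none
Why: Steglich esterification should acylate the secondary side-chain alcohol in preference to the strongly chelated peri-hydroxyls and the tertiary alcohol, as is usual for shikonin-type side-chain alcohols, with both stereocentres retained because only the O–H bond reacts and low temperature with catalytic DMAP limits epimerisation of the acid.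

**Compound list**

1 | 2-bromo-1,4-dimethoxybenzene | COc1ccc(OC)c(Br)c1 | starting material
2 | 1,1-dimethoxyethene | C=C(OC)OC | starting material
3 | 3,6-dimethoxybenzocyclobutenone dimethyl ketal (2,5,7,7-tetramethoxybicyclo[4.2.0]octa-1,3,5-triene) | COc1ccc(OC)c2c1CC2(OC)OC | intermediate
4 | 3,6-dimethoxybenzocyclobutenone | COc1ccc(OC)c2c1CC2=O | intermediate
5 | 2,2-dibromo-3,6-dimethoxybenzocyclobutenone | COc1ccc(OC)c2c1C(Br)(Br)C2=O | intermediate
6 | 3,6-dimethoxybenzocyclobutene-1,2-dione | COc1ccc(OC)c2c1C(=O)C2=O | intermediate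
7 | 3,6-dihydroxybenzocyclobutene-1,2-dione | Oc1ccc(O)c2c1C(=O)C2=O | intermediate
8 | 3,6-bis(tert-butyldimethylsilyloxy)benzocyclobutene-1,2-dione | CC(C)(C)[Si](C)(C)Oc1ccc(O[Si](C)(C)C(C)(C)C)c2c1C(=O)C2=O | intermediate
9 | 2-methylbut-3-en-2-ol | C=CC(C)(C)O | starting material
10 | (E)-but-2-enal | C/C=C/C=O | starting material
11 | (E)-4-hydroxy-4-methylpent-2-enal | CC(C)(O)/C=C/C=O | intermediate
12 | (E)-4-methyl-4-(triethylsilyloxy)pent-2-enal | CC[Si](CC)(CC)OC(C)(C)/C=C/C=O | intermediate
13 | ethynyltrimethylsilane | C#C[Si](C)(C)C | starting material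
14 | (3R,4E)-6-methyl-6-(triethylsilyloxy)-1-(trimethylsilyl)hept-4-en-1-yn-3-ol | C[Si](C)(C)C#C[C@H](O)/C=C/C(C)(C)O[Si](CC)(CC)CC | intermediate
15 | (3R,4E)-6-methyl-6-(triethylsilyloxy)hept-4-en-1-yn-3-ol | C#C[C@H](O)/C=C/C(C)(C)O[Si](CC)(CC)CC | intermediate
16 | (3R,4E)-6-methyl-3,6-bis(triethylsilyloxy)hept-4-en-1-yne | C#C[C@H](O[Si](CC)(CC)CC)/C=C/C(C)(C)O[Si](CC)(CC)CC | intermediate
17 | lithium acetylide of 16 | [Li]C#C[C@H](O[Si](CC)(CC)CC)/C=C/C(C)(C)O[Si](CC)(CC)CC | intermediate
18 | 2-hydroxy-2-[(3R,4E)-6-methyl-3,6-bis(triethylsilyloxy)hept-4-en-1-yn-1-yl]-3,6-bis(tert-butyldimethylsilyloxy)benzocyclobutenone (both carbinol epimers) | O=C1c2c(O[Si](C)(C)C(C)(C)C)ccc(O[Si](C)(C)C(C)(C)C)c2C1(O)C#C[C@H](O[Si](CC)(CC)CC)/C=C/C(C)(C)O[Si](CC)(CC)CC | intermediate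
19 | o-quinoid vinylketene from ring opening of 18 (exocyclic ketene and exocyclic hydroxy-enyne on adjacent ring carbons) | O=C=C1C(O[Si](C)(C)C(C)(C)C)=CC=C(O[Si](C)(C)C(C)(C)C)C1=C(O)C#C[C@H](O[Si](CC)(CC)CC)/C=C/C(C)(C)O[Si](CC)(CC)CC | intermediate
20 | 4-hydroxy-1-oxyl-naphthalen-3-yl diradical carrying the side chain at C2 | [O]c1c([C@H](O[Si](CC)(CC)CC)/C=C/C(C)(C)O[Si](CC)(CC)CC)[c]c(O)c2c(O[Si](C)(C)C(C)(C)C)ccc(O[Si](C)(C)C(C)(C)C)c12 | intermediate
21 | 5,8-bis(tert-butyldimethylsilyloxy)-2-[(1R,2E)-4-methyl-1,4-bis(triethylsilyloxy)pent-2-en-1-yl]naphthalene-1,4-dione | O=C1C([C@H](O[Si](CC)(CC)CC)/C=C/C(C)(C)O[Si](CC)(CC)CC)=CC(=O)c2c(O[Si](C)(C)C(C)(C)C)ccc(O[Si](C)(C)C(C)(C)C)c21 | intermediate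
22 | 2-[(1R,2E)-1,4-dihydroxy-4-methylpent-2-en-1-yl]-5,8-dihydroxynaphthalene-1,4-dione | O[C@H](/C=C/C(C)(C)O)C1=CC(=O)c2c(O)ccc(O)c2C1=O | intermediate
23 | (R)-2-methylbutanoic acid | CC[C@@H](C)C(=O)O | starting material
24 | (1R,2E)-1-(5,8-dihydroxy-1,4-dioxo-1,4-dihydronaphthalen-2-yl)-4-hydroxy-4-methylpent-2-en-1-yl (2R)-2-methylbutanoate | CC[C@@H](C)C(=O)O[C@H](/C=C/C(C)(C)O)C1=CC(=O)c2c(O)ccc(O)c2C1=O | target

**Step count**

Total step count: 13. Longest linear sequence: 8 steps (steps 1–5 or steps 6–10, then steps 11–13).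

**Steps most likely to fail**

Step 11. The lithium alkoxide may fragment or suffer O-to-O silyl migration before the quench, and the diradical may partition toward five-membered (alkylidene-indanedione) closure or unproductive hydrogen abstraction. The fallback replaces the diradical pathway by the closed-shell electrocyclic ring expansion of an alkenyl carbinol. It sets out from 16 and 8 and returns at 21. Hydrozirconation of 16 with Cp2Zr(H)Cl in THF followed by iodine should give (1E,3R,4E)-1-iodo-6-methyl-3,6-bis(triethylsilyloxy)hepta-1,4-diene F1. Iodine–lithium exchange with t-BuLi in Et2O at −78 °C and addition to dione 8, again with a cold NH4Cl quench, should give the 2-alkenyl-2-hydroxybenzocyclobutenone F2. Heating F2 in toluene should bring about ring opening, 6π-electrocyclisation of the dienylketene and tautomerisation to the naphthalene-1,4-diol F3. Oxidation of F3 with Ag2O in Et2O should then deliver quinone 21.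

Step 8. Facial selectivity in the alkynyl transfer to the γ-silyloxy enal may be insufficient or reversed, and conjugate addition may compete. The fallback sets the stereocentre by ketone reduction instead. It sets out from 12 and 13 and returns at 14. Addition of lithium trimethylsilylacetylide (13, n-BuLi, THF, −78 °C) to 12 should give the racemic propargylic alcohol F4. Oxidation with MnO2 in CH2Cl2 should give the enynone F5. Noyori asymmetric transfer hydrogenation of F5 with RuCl(p-cymene)[(R,R)-TsDPEN] in i-PrOH, with the alkyne acting as the directing π-substituent, should then give (R)-alcohol 14.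

Step 13. Acylation of the phenolic or tertiary hydroxyls may compete, the doubly activated secondary carbinol may ionise, and the activated α-branched acid may epimerise. The fallback changes the order of deprotection so that the phenols are blocked during acylation. It sets out from 21 and returns at 24. Selective methanolysis of the two triethylsilyl ethers with PPTS in MeOH at 0 °C should give the bis(aryl silyl ether) diol F6. Steglich esterification of F6 with 23 (DCC, cat. DMAP, CH2Cl2, 0 °C) should give the ester F7. Removal of the two aryl silyl ethers from F7 with HF·pyridine/pyridine in THF at 0 °C should then give 24.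

**Further compounds**

F1 | step 11 | (1E,3R,4E)-1-iodo-6-methyl-3,6-bis(triethylsilyloxy)hepta-1,4-diene | I/C=C/[C@H](O[Si](CC)(CC)CC)/C=C/C(C)(C)O[Si](CC)(CC)CC
F2 | step 11 | 2-hydroxy-2-[(1E,3S,4E)-6-methyl-3,6-bis(triethylsilyloxy)hepta-1,4-dien-1-yl]-3,6-bis(tert-butyldimethylsilyloxy)benzocyclobutenone (both carbinol epimers) | O=C1c2c(O[Si](C)(C)C(C)(C)C)ccc(O[Si](C)(C)C(C)(C)C)c2C1(O)/C=C/[C@H](O[Si](CC)(CC)CC)/C=C/C(C)(C)O[Si](CC)(CC)CC
F3 | step 11 | 5,8-bis(tert-butyldimethylsilyloxy)-2-[(1R,2E)-4-methyl-1,4-bis(triethylsilyloxy)pent-2-en-1-yl]naphthalene-1,4-diol | Oc1c([C@H](O[Si](CC)(CC)CC)/C=C/C(C)(C)O[Si](CC)(CC)CC)cc(O)c2c(O[Si](C)(C)C(C)(C)C)ccc(O[Si](C)(C)C(C)(C)C)c12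
F4 | step 8 | racemic (E)-6-methyl-6-(triethylsilyloxy)-1-(trimethylsilyl)hept-4-en-1-yn-3-ol | C[Si](C)(C)C#CC(O)/C=C/C(C)(C)O[Si](CC)(CC)CC
F5 | step 8 | (E)-6-methyl-6-(triethylsilyloxy)-1-(trimethylsilyl)hept-4-en-1-yn-3-one | C[Si](C)(C)C#CC(=O)/C=C/C(C)(C)O[Si](CC)(CC)CC
F6 | step 13 | 5,8-bis(tert-butyldimethylsilyloxy)-2-[(1R,2E)-1,4-dihydroxy-4-methylpent-2-en-1-yl]naphthalene-1,4-dione | O[C@H](/C=C/C(C)(C)O)C1=CC(=O)c2c(O[Si](C)(C)C(C)(C)C)ccc(O[Si](C)(C)C(C)(C)C)c2C1=O
F7 | step 13 | (1R,2E)-1-[5,8-bis(tert-butyldimethylsilyloxy)-1,4-dioxo-1,4-dihydronaphthalen-2-yl]-4-hydroxy-4-methylpent-2-en-1-yl (2R)-2-methylbutanoate | CC[C@@H](C)C(=O)O[C@H](/C=C/C(C)(C)O)C1=CC(=O)c2c(O[Si](C)(C)C(C)(C)C)ccc(O[Si](C)(C)C(C)(C)C)c2C1=O
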